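**Plan**

- The target is a 6,8''-linked biflavone: unit 1 (5-hydroxy-7-methoxy-4'-hydroxyflavone) is joined through C6, unit 2 (apigenin) through C8''.
- After the benzyl and 7-O-methyl groups, the retrosynthesis cuts ring A of unit 1 at C6–C7, the ring bond beside the biaryl axis. This is possible because C5, C7 and C8a of that ring all bear oxygen: C7/C8 come from an acetic ester on C8a and C5/C6 from an arylacetyl ketone on C4a of a 4-pyranone, and their enol derivatives span a triene across C4a=C8a.
- The pyranone is cut at O1–C8a and C4–C4a into an aroylketene and a 3,5-diketo ester. The diketo ester is cut at C4a–C5 into methyl acetoacetate and a (flavon-8''-yl)acetic acid, and that acid at C8''–CH2 back to 8-iodoapigenin tribenzyl ether.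
- Forward: unit 2 is complete from the start (apigenin). The two-carbon arm and then the acetoacetate unit are joined to C8'', the pyranone ring of unit 1 is closed next, and ring A of unit 1 is closed last. The biaryl bond is therefore the old aryl–CH2 bond and is never made by coupling two flavones.
- Stereochemistry: the target has no stereocentre and its axis is not specified. The only geometry that matters on the way, the (Z)-enol ether, is set under thermodynamic control and disappears on aromatisation.

Key step: step 9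

Assumption: the target SMILES fixes no configuration at the 6,8''-axis, so the axis is left uncontrolled (racemic material if rotation is slow); zinc reagent 4 is bought as its ether solution.

**Route**

Step 1
Reactants: 1 apigenin
Product: 2 5,7,4'-tri-O-benzylapigenin
Conditions: BnBr (4 equiv), K2CO3, DMF, 80 °C
Reagents that add atoms: benzyl bromide, BrCc1ccccc1
Why: Williamson ether synthesis; hot DMF with excess benzyl bromide should also alkylate the hydrogen-bonded 5-hydroxyl.

Step 2
Reactants: 2 5,7,4'-tri-O-benzylapigenin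
Product: 3 8-iodo-5,7,4'-tri-O-benzylapigenin
Conditions: I2, CF3CO2Ag, CH2Cl2, 20 °C
Reagents that add atoms: iodine, [I][I]
Why: Electrophilic aromatic iodination with silver-activated iodine; 5,7-dialkoxyflavones whose 5-oxygen is alkylated are iodinated at C8, between the 7-alkoxy group and the ring oxygen.

Step 3
Reactants: 3 8-iodo-5,7,4'-tri-O-benzylapigenin; 4 (2-tert-butoxy-2-oxoethyl)zinc chloride
Product: 5 tert-butyl 2-(5,7,4'-tri-O-benzylapigenin-8-yl)acetate
Conditions: Pd2(dba)3 (2.5 mol %), XPhos (10 mol %), THF, 60 °C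
Reagents that add atoms: none
Why: Negishi-type cross-coupling of a Reformatsky reagent with an aryl iodide; the bulky biarylphosphine should allow coupling at the doubly ortho-substituted carbon, and the zinc enolate leaves the flavone carbonyl and the benzyl ethers alone.

Step 4
Reactants: 5 tert-butyl 2-(5,7,4'-tri-O-benzylapigenin-8-yl)acetate
Product: 6 2-(5,7,4'-tri-O-benzylapigenin-8-yl)acetic acid
Conditions: TFA, CH2Cl2 (1:4), 0 → 20 °C
Reagents that add atoms: none
Why: Acidolysis of a tert-butyl ester with loss of isobutene; aryl benzyl ethers and the flavone should survive short exposure to dilute TFA.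

Step 5
Reactants: 6 2-(5,7,4'-tri-O-benzylapigenin-8-yl)acetic acid; 7 methyl acetoacetate
Product: 10 methyl 3,5-dioxo-6-(5,7,4'-tri-O-benzylapigenin-8-yl)hexanoate, via acyl imidazolide 8 (not isolated), via acetoacetate dianion 9 (not isolated)
Conditions: 6, CDI, THF, 20 °C; added to 7 (2.5 equiv) + lithium diisopropylamide (5 equiv), THF, −78 → 0 °C; 1 M HCl quench
Reagents that add atoms: none
Why: Claisen-type acylation of the acetoacetate dianion at its terminal carbon by an acyl imidazolide; the excess dianion takes up the acidic diketo ester as it forms.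

Step 6
Reactants: 11 Meldrum's acid; 12 4-(benzyloxy)benzoyl chloride
Product: 13 5-{[4-(benzyloxy)phenyl](hydroxy)methylidene}-2,2-dimethyl-1,3-dioxane-4,6-dione
Conditions: pyridine (2.2 equiv), DMAP (cat.), CH2Cl2, 0 → 20 °C
Reagents that add atoms: none
Why: C-acylation of Meldrum's acid by an acid chloride, which gives the enolised acyl Meldrum's acid used as the aroylketene source.

Step 7
Reactants: 10 methyl 3,5-dioxo-6-(5,7,4'-tri-O-benzylapigenin-8-yl)hexanoate; 13 5-{[4-(benzyloxy)phenyl](hydroxy)methylidene}-2,2-dimethyl-1,3-dioxane-4,6-dione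
Product: 16 methyl 2-{6-[4-(benzyloxy)phenyl]-4-oxo-3-[(5,7,4'-tri-O-benzylapigenin-8-yl)acetyl]-4H-pyran-2-yl}acetate, via aroylketene 14 (not isolated), via tetraketo ester 15 (not isolated)
Conditions: 13 (1.3 equiv), PhMe, 100 °C; then p-TsOH·H2O (0.1 equiv), 80 °C
Reagents that add atoms: none
Why: Thermal fragmentation of the acyl Meldrum's acid gives the aroylketene, which C-acylates the carbon between the two ketones (acylketene acylation of a 1,3-diketone, the way 3-acyl-4-pyranones are made), and acid-catalysed cyclodehydration should close the pyranone onto the ketone beside the CH2CO2Me group, the more electrophilic and less hindered of the two candidates.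

Step 8
Reactants: 16 methyl 2-{6-[4-(benzyloxy)phenyl]-4-oxo-3-[(5,7,4'-tri-O-benzylapigenin-8-yl)acetyl]-4H-pyran-2-yl}acetate
Product: 17 6-[4-(benzyloxy)phenyl]-2-[2-methoxy-2-(tert-butyldimethylsilyloxy)ethenyl]-3-[(Z)-1-(tert-butyldimethylsilyloxy)-2-(5,7,4'-tri-O-benzylapigenin-8-yl)ethenyl]-4H-pyran-4-one
Conditions: TBSOTf (2.4 equiv), Et3N (3 equiv), CH2Cl2, −78 → 0 °C; pentane / cold aq. NaHCO3 work-up, used at once
Reagents that add atoms: tert-butyldimethylsilyl trifluoromethanesulfonate, CC(C)(C)[Si](C)(C)OS(=O)(=O)C(F)(F)F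
Why: Soft enolisation with a silyl triflate and a tertiary amine; the benzylic ketone should give the (Z)-silyl enol ether (pyranone and flavonyl group trans) and the CH2 between ester and pyranone, a vinylogous 1,3-dicarbonyl position, the silyl ketene acetal, with the crowded ring carbonyl oxygen left free.

Step 9
Reactants: 17 6-[4-(benzyloxy)phenyl]-2-[2-methoxy-2-(tert-butyldimethylsilyloxy)ethenyl]-3-[(Z)-1-(tert-butyldimethylsilyloxy)-2-(5,7,4'-tri-O-benzylapigenin-8-yl)ethenyl]-4H-pyran-4-one
Product: 19 4',5'',7'',4'''-tetra-O-benzyl-5,7-bis-O-(tert-butyldimethylsilyl)agathisflavone, via mixed-ketal cyclohexadiene 18 (not isolated)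
Conditions: degassed o-xylene (0.01 M), 140 °C, sealed tube
Reagents that add atoms: none
Why: Proposed new method: the ketene acetal C7=C8, the ring bond C8a=C4a and the enol ether C5=C6 form a 1,3,5-hexatriene whose central double bond is held cis by the pyranone, and heating should bring about a thermal disrotatory 6π electrocyclisation that makes the C6–C7 bond and closes ring A as the six-membered cyclohexadiene 18. In 18 the new sp3 carbon C7 is a mixed methyl silyl ketal next to the hydrogen at C6, so loss of methanol follows, which makes ring A aromatic as its 5,7-bis(silyl ether) and restores the 4-pyranone. The closest known reactions are the thermal electrocyclisation of oxygenated 1,3,5-hexatrienes with loss of an alcohol to give arenes and the aromatisation of cycloadducts of 1-methoxy-1-silyloxy dienes. The two sp3 centres of 18 (C6 and C7) are lost again, so no stereocentre has to be controlled; the biaryl axis arises without control. The step needs the two termini to meet although C6 carries the bulky flavonyl group: the (Z)-enol ether turns that group outward and only hydrogen inward, so the single inward substituent is an oxygen on C7. If silanol leaves instead of methanol the 7-methyl ether forms, which step 10 turns into 21, so either elimination serves the route.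

Step 10
Reactants: 19 4',5'',7'',4'''-tetra-O-benzyl-5,7-bis-O-(tert-butyldimethylsilyl)agathisflavone
Product: 20 4',5'',7'',4'''-tetra-O-benzylagathisflavone
Conditions: TBAF (2.2 equiv), AcOH (2.2 equiv), THF, 0 °C
Reagents that add atoms: none
Why: Fluoride cleavage of aryl silyl ethers, buffered with acetic acid so that the phenoxides are protonated at once; benzyl ethers are untouched.

Step 11
Reactants: 20 4',5'',7'',4'''-tetra-O-benzylagathisflavone
Product: 21 4',5'',7'',4'''-tetra-O-benzyl-7-O-methylagathisflavone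
Conditions: MeI (1.1 equiv), K2CO3 (1.2 equiv), acetone, 40 °C
Reagents that add atoms: iodomethane, CI
Why: Williamson methylation; the 7-hydroxyl is the free, acidic phenol, while the 5-hydroxyl is held in a hydrogen bond to the C4 carbonyl and should stay unalkylated with one equivalent of iodomethane.

Step 12
Reactants: 21 4',5'',7'',4'''-tetra-O-benzyl-7-O-methylagathisflavone
Product: 22 7-O-methylagathisflavone (CNP0246647.0)
Conditions: H2 (1 atm), 10% Pd/C, THF/MeOH, 20 °C
Reagents that add atoms: none
Why: Hydrogenolysis of the four benzyl ethers over palladium; the methyl ether and the flavone C2=C3 bonds should be unaffected if the reaction is stopped at full debenzylation.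

**Compound list**

1 | apigenin | O=c1cc(-c2ccc(O)cc2)oc2cc(O)cc(O)c12 | starting material
2 | 5,7,4'-tri-O-benzylapigenin | O=c1cc(-c2ccc(OCc3ccccc3)cc2)oc2cc(OCc3ccccc3)cc(OCc3ccccc3)c12 | intermediate
3 | 8-iodo-5,7,4'-tri-O-benzylapigenin | O=c1cc(-c2ccc(OCc3ccccc3)cc2)oc2c(I)c(OCc3ccccc3)cc(OCc3ccccc3)c12 | intermediate
4 | (2-tert-butoxy-2-oxoethyl)zinc chloride | CC(C)(C)OC(=O)C[Zn]Cl | starting material
5 | tert-butyl 2-(5,7,4'-tri-O-benzylapigenin-8-yl)acetate | CC(C)(C)OC(=O)Cc1c(OCc2ccccc2)cc(OCc2ccccc2)c2c(=O)cc(-c3ccc(OCc4ccccc4)cc3)oc12 | intermediate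
6 | 2-(5,7,4'-tri-O-benzylapigenin-8-yl)acetic acid | OC(=O)Cc1c(OCc2ccccc2)cc(OCc2ccccc2)c2c(=O)cc(-c3ccc(OCc4ccccc4)cc3)oc12 | intermediate
7 | methyl acetoacetate | COC(=O)CC(C)=O | starting material
8 | acyl imidazolide of 6 | O=C(Cc1c(OCc2ccccc2)cc(OCc2ccccc2)c2c(=O)cc(-c3ccc(OCc4ccccc4)cc3)oc12)n1ccnc1 | intermediate
9 | dilithium dianion of methyl acetoacetate | [Li+].[Li+].[CH2-]C(=O)[CH-]C(=O)OC | intermediate
10 | methyl 3,5-dioxo-6-(5,7,4'-tri-O-benzylapigenin-8-yl)hexanoate | COC(=O)CC(=O)CC(=O)Cc1c(OCc2ccccc2)cc(OCc2ccccc2)c2c(=O)cc(-c3ccc(OCc4ccccc4)cc3)oc12 | intermediate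
11 | Meldrum's acid | CC1(C)OC(=O)CC(=O)O1 | starting material
12 | 4-(benzyloxy)benzoyl chloride | O=C(Cl)c1ccc(OCc2ccccc2)cc1 | starting material
13 | 5-{[4-(benzyloxy)phenyl](hydroxy)methylidene}-2,2-dimethyl-1,3-dioxane-4,6-dione | CC1(C)OC(=O)C(=C(O)c2ccc(OCc3ccccc3)cc2)C(=O)O1 | intermediate
14 | [4-(benzyloxy)benzoyl]ketene | O=C=CC(=O)c1ccc(OCc2ccccc2)cc1 | intermediate
15 | methyl 4-{3-[4-(benzyloxy)phenyl]-3-oxopropanoyl}-3,5-dioxo-6-(5,7,4'-tri-O-benzylapigenin-8-yl)hexanoate | COC(=O)CC(=O)C(C(=O)CC(=O)c1ccc(OCc2ccccc2)cc1)C(=O)Cc1c(OCc2ccccc2)cc(OCc2ccccc2)c2c(=O)cc(-c3ccc(OCc4ccccc4)cc3)oc12 | intermediate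
16 | methyl 2-{6-[4-(benzyloxy)phenyl]-4-oxo-3-[(5,7,4'-tri-O-benzylapigenin-8-yl)acetyl]-4H-pyran-2-yl}acetate | COC(=O)Cc1oc(-c2ccc(OCc3ccccc3)cc2)cc(=O)c1C(=O)Cc1c(OCc2ccccc2)cc(OCc2ccccc2)c2c(=O)cc(-c3ccc(OCc4ccccc4)cc3)oc12 | intermediate
17 | 6-[4-(benzyloxy)phenyl]-2-[2-methoxy-2-(tert-butyldimethylsilyloxy)ethenyl]-3-[(Z)-1-(tert-butyldimethylsilyloxy)-2-(5,7,4'-tri-O-benzylapigenin-8-yl)ethenyl]-4H-pyran-4-one (ketene acetal geometry not defined) | COC(O[Si](C)(C)C(C)(C)C)=Cc1oc(-c2ccc(OCc3ccccc3)cc2)cc(=O)c1/C(O[Si](C)(C)C(C)(C)C)=C/c1c(OCc2ccccc2)cc(OCc2ccccc2)c2c(=O)cc(-c3ccc(OCc4ccccc4)cc3)oc12 | intermediate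
18 | 2-[4-(benzyloxy)phenyl]-5,7-bis(tert-butyldimethylsilyloxy)-7-methoxy-6-(5,7,4'-tri-O-benzylapigenin-8-yl)-6,7-dihydro-4H-chromen-4-one (C6 and C7 not defined, both centres are lost) | COC1(O[Si](C)(C)C(C)(C)C)C=C2OC(-c3ccc(OCc4ccccc4)cc3)=CC(=O)C2=C(O[Si](C)(C)C(C)(C)C)C1c1c(OCc2ccccc2)cc(OCc2ccccc2)c2c(=O)cc(-c3ccc(OCc4ccccc4)cc3)oc12 | intermediate
19 | 4',5'',7'',4'''-tetra-O-benzyl-5,7-bis-O-(tert-butyldimethylsilyl)agathisflavone | CC(C)(C)[Si](C)(C)Oc1cc2oc(-c3ccc(OCc4ccccc4)cc3)cc(=O)c2c(O[Si](C)(C)C(C)(C)C)c1-c1c(OCc2ccccc2)cc(OCc2ccccc2)c2c(=O)cc(-c3ccc(OCc4ccccc4)cc3)oc12 | intermediate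
20 | 4',5'',7'',4'''-tetra-O-benzylagathisflavone | Oc1cc2oc(-c3ccc(OCc4ccccc4)cc3)cc(=O)c2c(O)c1-c1c(OCc2ccccc2)cc(OCc2ccccc2)c2c(=O)cc(-c3ccc(OCc4ccccc4)cc3)oc12 | intermediate
21 | 4',5'',7'',4'''-tetra-O-benzyl-7-O-methylagathisflavone | COc1cc2oc(-c3ccc(OCc4ccccc4)cc3)cc(=O)c2c(O)c1-c1c(OCc2ccccc2)cc(OCc2ccccc2)c2c(=O)cc(-c3ccc(OCc4ccccc4)cc3)oc12 | intermediate
22 | 7-O-methylagathisflavone (CNP0246647.0) | COc1cc2oc(-c3ccc(O)cc3)cc(=O)c2c(O)c1-c1c(O)cc(O)c2c(=O)cc(-c3ccc(O)cc3)oc12 | target

**Step count**

Total: 12 steps. Longest linear sequence: 11 steps (steps 1–5 and 7–12, from apigenin); step 6 is a one-step side branch.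

**Steps most likely to fail**

1. Step 9. The carbon that carries the doubly ortho-substituted flavonyl group must bond to a carbon bearing two oxygen substituents, so the triene ends may not reach bonding distance before the ketene acetal is desilylated or decomposes. The fallback uses known chemistry and makes the axis by Suzuki–Miyaura coupling of two flavones; it sets out from 3 and 1 and returns at 21. Miyaura borylation of 3 (bis(pinacolato)diboron, Pd(dppf)Cl2, KOAc, dioxane, 90 °C) should give 5,7,4'-tri-O-benzylapigenin-8-boronic acid pinacol ester F1. Apigenin 1 would be methylated at its most acidic 7-hydroxyl (MeI 1 equiv, K2CO3, acetone) to genkwanin F2, benzylated at the 4'-hydroxyl (BnBr, K2CO3, DMF) to 4'-O-benzylgenkwanin F3, and iodinated beside the free 5-hydroxyl (benzyltrimethylammonium dichloroiodate, CaCO3, CH2Cl2/MeOH) to 6-iodo-4'-O-benzylgenkwanin F4. Coupling of F1 with F4 (Pd(OAc)2, SPhos, K3PO4, toluene/H2O, 100 °C) should give 21.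

2. Step 7. The triacylmethane intermediate may close onto the arylacetyl ketone instead of the ketone beside the ester, giving the regioisomeric pyranone, or the ketene may O-acylate the enol. The fallback fixes the site of ring closure on an isolable compound before the ring forms; it sets out from 10 (with 13) and returns at 16. Condensation of 10 with pyrrolidine (PhMe, 4 Å molecular sieves, 20 °C) should give the enaminone methyl (E)-5-oxo-3-(pyrrolidin-1-yl)-6-(5,7,4'-tri-O-benzylapigenin-8-yl)hex-3-enoate F5, whose regiochemistry can be proved by HMBC and purified. Heating F5 with 13 (PhMe, 100 °C) lets the aroylketene acylate the enaminone carbon, and the ring oxygen can then only bond to the carbon that loses pyrrolidine, giving 16.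

3. Step 8. Silylation may take place on the pyranone carbonyl oxygen with an exocyclic double bond to the ring instead of on the ester oxygen, or the ketene acetal may be protodesilylated on isolation; either way no triene for step 9 is at hand. The fallback closes the same C6–C7 bond by enolate chemistry; it sets out from 16 and returns at 20. Heating 16 with Mg(OMe)2 in MeOH (65 °C) should bring about a Claisen condensation of the ketone α-carbon onto the ester under equilibrating, chelating conditions, as in the cyclisation of polyketo esters to acylphloroglucinols, and tautomerisation gives the 5,7-dihydroxy ring of 20 directly.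

**Further compounds**

F1 | step 9 | 5,7,4'-tri-O-benzylapigenin-8-boronic acid pinacol ester | CC1(C)OB(OC1(C)C)c1c(OCc2ccccc2)cc(OCc2ccccc2)c2c(=O)cc(-c3ccc(OCc4ccccc4)cc3)oc12
F2 | step 9 | genkwanin | COc1cc(O)c2c(=O)cc(-c3ccc(O)cc3)oc2c1
F3 | step 9 | 4'-O-benzylgenkwanin | COc1cc(O)c2c(=O)cc(-c3ccc(OCc4ccccc4)cc3)oc2c1
F4 | step 9 | 6-iodo-4'-O-benzylgenkwanin | COc1cc2oc(-c3ccc(OCc4ccccc4)cc3)cc(=O)c2c(O)c1I
F5 | step 7 | methyl (E)-5-oxo-3-(pyrrolidin-1-yl)-6-(5,7,4'-tri-O-benzylapigenin-8-yl)hex-3-enoate | COC(=O)C/C(N1CCCC1)=C\C(=O)Cc1c(OCc2ccccc2)cc(OCc2ccccc2)c2c(=O)cc(-c3ccc(OCc4ccccc4)cc3)oc12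
F0 | step 8 | none | none
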